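## Retrosynthetic overview

1. Target 32 ⇐ C20 alcohol 31 ⇐ PMB ether 30. The ready-made butenolide ring is attached last by a Pd-catalysed sp3–sp2 Negishi coupling (C12–C13) of decalin alkylzinc 29 with 3-bromofuran-2(5H)-one 28.
2. Decalin 23 ⇐ acyclic β-keto ester diene 22 by a new Cu(II)/BOX-electrocatalytic enantioselective oxidative radical bicyclisation. Ring A closes first (C4–C5), then ring B (C9–C10); all four stereocentres and the 8(17)-methylene are set here. The C3 ketone is then removed.
3. 22 ⇐ Pd-catalysed sp2–sp3 Negishi union (C5–C6) of (Z)-vinyl iodide 11 with homoallylzinc 21.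
4. 11 ⇐ Cu-catalysed anti-carbomagnesiation/iodination of propargyl alcohol, then aldol/oxidation with methyl propionate. 21 ⇐ Zr-catalysed methylalumination of but-3-yn-1-ol and alanate opening of ethylene oxide.

Assumption: the (S,S)-t-Bu-BOX ligand is taken to expose the enolate face that leads to the (4S,5R,9S,10S) series; if the sense of induction proves opposite, the (R,R)-ligand is used.

Labdane numbering is used for the bicyclic compounds (C19 = ester carbon, C20 = angular carbon on C10, C17 = exocyclic methylene carbon).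

## Route

Step 1
Reactants: 1 2-(2-bromoethyl)-1,3-dioxolane; 2 prop-2-yn-1-ol
Product: 5 (2Z)-2-[2-(1,3-dioxolan-2-yl)ethyl]-3-iodoprop-2-en-1-ol, via Grignard reagent 3 (not isolated), via alkenylmagnesium alkoxide 4 (not isolated)
Conditions: Mg, THF, 25 °C; then 2 (0.4 equiv), CuI (10 mol%), THF, 0 °C → rt; then I2, −20 °C → rt; H2O
Reagents that add atoms: iodine (II)
Why: Cu-catalysed anti-carbomagnesiation of propargyl alcohol (Duboudin–Jousseaume reaction) puts the alkyl group on C2 and magnesium on C3, held cis to the alkoxide in a five-membered chelate, so iodinolysis with retention gives only the Z iodide (I cis to CH2OH), which fixes the later C5=C10 geometry.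

Step 2
Reactants: 5 (2Z)-2-[2-(1,3-dioxolan-2-yl)ethyl]-3-iodoprop-2-en-1-ol
Product: 6 2-[(3Z)-4-iodo-3-{[(4-methoxybenzyl)oxy]methyl}but-3-en-1-yl]-1,3-dioxolane
Conditions: NaH, PMBCl, Bu4NI (cat.), THF/DMF, 0 °C → rt
Reagents that add atoms: 4-methoxybenzyl chloride (COc1ccc(CCl)cc1)
Why: Williamson etherification of the primary allylic alkoxide; the dioxolane is base-stable and the vinyl iodide has no hydrogen on the adjacent alkene carbon to eliminate.

Step 3
Reactants: 6 2-[(3Z)-4-iodo-3-{[(4-methoxybenzyl)oxy]methyl}but-3-en-1-yl]-1,3-dioxolane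
Product: 7 (4Z)-5-iodo-4-{[(4-methoxybenzyl)oxy]methyl}pent-4-enal
Conditions: 1 M aq HCl, THF, rt
Reagents that add atoms: water (O)
Why: Acid-catalysed acetal hydrolysis; the PMB ether and vinyl iodide are stable to dilute aqueous acid at room temperature.

Step 4
Reactants: 7 (4Z)-5-iodo-4-{[(4-methoxybenzyl)oxy]methyl}pent-4-enal; 8 methyl propionate
Product: 10 methyl (6Z)-3-hydroxy-7-iodo-6-{[(4-methoxybenzyl)oxy]methyl}-2-methylhept-6-enoate, via lithium ester enolate 9 (not isolated)
Conditions: LDA, THF, −78 °C; then 7, −78 °C; AcOH quench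
Reagents that add atoms: none
Why: Aldol addition of the lithium ester enolate to the unhindered aldehyde at −78 °C is much faster than any reaction at the vinyl iodide; the two new stereocentres form as a mixture that is erased in steps 5 and 12.

Step 5
Reactants: 10 methyl (6Z)-3-hydroxy-7-iodo-6-{[(4-methoxybenzyl)oxy]methyl}-2-methylhept-6-enoate
Product: 11 methyl (6Z)-7-iodo-6-{[(4-methoxybenzyl)oxy]methyl}-2-methyl-3-oxohept-6-enoate
Conditions: Dess–Martin periodinane, CH2Cl2, 0 °C → rt
Reagents that add atoms: none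
Why: Dess–Martin oxidation of the secondary carbinol gives the α-methyl β-keto ester without touching the PMB ether or the vinyl iodide.

Step 6
Reactants: 12 but-3-yn-1-ol
Product: 13 tert-butyl(but-3-yn-1-yloxy)dimethylsilane
Conditions: TBSCl, imidazole, CH2Cl2, 0 °C → rt
Reagents that add atoms: tert-butyldimethylsilyl chloride (CC(C)(C)[Si](C)(C)Cl)
Why: Standard silylation masks the O–H for the organoaluminium chemistry that follows.

Step 7
Reactants: 13 tert-butyl(but-3-yn-1-yloxy)dimethylsilane; 14 ethylene oxide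
Product: 17 (3E)-6-{[tert-butyl(dimethyl)silyl]oxy}-4-methylhex-3-en-1-ol, via alkenyldimethylalane 15 (not isolated), via lithium alkenylaluminate 16 (not isolated)
Conditions: Me3Al (2 equiv), Cp2ZrCl2 (20 mol%), CH2Cl2, 0 °C → rt; evaporate volatiles; n-BuLi, hexane, 0 °C; then 14, THF, −30 °C → rt; H2O
Reagents that add atoms: trimethylaluminium (C[Al](C)C)
Why: Negishi Zr-catalysed syn-methylalumination places CH3 on the internal carbon and Al on the terminus, and the derived alkenylalanate opens ethylene oxide with retention, so the E-C8=C9 olefin is set here.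

Step 8
Reactants: 17 (3E)-6-{[tert-butyl(dimethyl)silyl]oxy}-4-methylhex-3-en-1-ol
Product: 18 {[(3E)-6-bromo-3-methylhex-3-en-1-yl]oxy}(tert-butyl)dimethylsilane
Conditions: CBr4, PPh3, 2,6-lutidine (cat.), CH2Cl2, 0 °C
Reagents that add atoms: carbon tetrabromide (BrC(Br)(Br)Br)
Why: Appel bromination of the primary alcohol under buffered conditions leaves the TBS ether and the trisubstituted alkene intact.

Step 9
Reactants: 18 {[(3E)-6-bromo-3-methylhex-3-en-1-yl]oxy}(tert-butyl)dimethylsilane
Product: 19 (3E)-6-bromo-3-methylhex-3-en-1-ol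
Conditions: CSA (10 mol%), MeOH, 0 °C → rt
Reagents that add atoms: none
Why: Acid-catalysed methanolysis of the primary TBS ether; the homoallylic bromide is inert and fluoride is avoided.

Step 10
Reactants: 19 (3E)-6-bromo-3-methylhex-3-en-1-ol
Product: 20 (3E)-6-bromo-1-iodo-3-methylhex-3-ene
Conditions: I2, PPh3, imidazole, CH2Cl2, 0 °C → rt
Reagents that add atoms: iodine (II)
Why: Appel-type (Garegg–Samuelsson) iodination by SN2 at the primary carbon gives a dihalide whose two ends differ in reactivity toward zinc.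

Step 11
Reactants: 20 (3E)-6-bromo-1-iodo-3-methylhex-3-ene; 11 methyl (6Z)-7-iodo-6-{[(4-methoxybenzyl)oxy]methyl}-2-methyl-3-oxohept-6-enoate
Product: 22 methyl (6Z,10E)-13-bromo-6-{[(4-methoxybenzyl)oxy]methyl}-2,10-dimethyl-3-oxotrideca-6,10-dienoate, via homoallylzinc iodide 21 (not isolated)
Conditions: 20 (1.5 equiv), Zn dust (BrCH2CH2Br/TMSCl-activated), THF, 30 °C; then 11, Pd(P(t-Bu)3)2 (3 mol%), THF, 0 °C → rt
Reagents that add atoms: none
Why: Negishi sp3–sp2 cross-coupling: zinc inserts selectively into the C–I bond, the Z-iodide couples with retention, the fast Pd/P(t-Bu)3 catalyst should outrun protonolysis of the alkylzinc by the β-keto ester C–H, and this catalyst does not activate the primary alkyl bromide.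

Step 12
Reactants: 22 methyl (6Z,10E)-13-bromo-6-{[(4-methoxybenzyl)oxy]methyl}-2,10-dimethyl-3-oxotrideca-6,10-dienoate
Product: 23 methyl 12-bromo-20-[(4-methoxybenzyl)oxy]-3-oxo-13,14,15,16-tetranorlabd-8(17)-en-19-oate
Conditions: Cu(OTf)2 (15 mol%), (S,S)-t-Bu-BOX (18 mol%), 2,6-lutidine (1 equiv), LiClO4, MeCN/CF3CH2OH 9:1, carbon-felt anode/Pt cathode, undivided cell, 2.2 F/mol, 0 °C
Reagents that add atoms: none
Why: Proposed new method: the chiral Cu(II)–BOX complex binds 22 as its square-planar β-keto ester enolate, and one-electron anodic oxidation gives a Cu-chelated electrophilic α-radical shielded on one face by a ligand tert-butyl group, so 6-endo attack on the C5=C10 alkene sets C4 (ester axial, methyl equatorial) and C5; the tertiary C10 radical then closes ring B through a chair–chair transition state (trans-decalin, equatorial C9 side chain from the E-alkene), and the tertiary C8 radical is captured by Cu(II) and undergoes Hofmann-selective β-hydride elimination to the 8(17)-methylene while Cu(I) is reoxidised at the anode and protons are reduced at the cathode; the closest known reaction types are the stoichiometric Mn(OAc)3/Cu(OAc)2 oxidative radical polycyclisation of α-methyl β-keto esters (racemic), chiral-Lewis-acid-templated group-transfer radical cyclisations of α-halo β-keto esters, and anodically turned-over Cu/BOX radical catalysis.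

Step 13
Reactants: 23 methyl 12-bromo-20-[(4-methoxybenzyl)oxy]-3-oxo-13,14,15,16-tetranorlabd-8(17)-en-19-oate
Product: 25 methyl 12-bromo-20-[(4-methoxybenzyl)oxy]-13,14,15,16-tetranorlabd-8(17)-en-19-oate, via tosylhydrazone 24 (not isolated)
Conditions: TsNHNH2, PPTS (10 mol%), EtOH, 70 °C; evaporate; catecholborane, CHCl3, 0 °C → rt; then NaOAc·3H2O, reflux
Reagents that add atoms: none
Why: Kabalka variant of the Caglioti tosylhydrazone reduction: hydride addition then acetate-induced loss of sulfinate and N2 gives the C3 methylene under conditions that spare the hindered ester, PMB ether, primary bromide and exocyclic alkene; no stereocentre is touched.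

Step 14
Reactants: 26 furan-2(5H)-one
Product: 28 3-bromofuran-2(5H)-one, via dibromolactone 27 (not isolated)
Conditions: Br2, CH2Cl2, rt → reflux; then Et3N, 0 °C
Reagents that add atoms: bromine (BrBr)
Why: Bromine addition to the butenolide followed by E2 loss of HBr through the acidic α-hydrogen gives the α-bromobutenolide, which is made fresh because it is base- and storage-sensitive.

Step 15
Reactants: 25 methyl 12-bromo-20-[(4-methoxybenzyl)oxy]-13,14,15,16-tetranorlabd-8(17)-en-19-oate; 28 3-bromofuran-2(5H)-one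
Product: 30 methyl 20-[(4-methoxybenzyl)oxy]labda-8(17),13-dien-16,15-olid-19-oate, via alkylzinc bromide 29 (not isolated)
Conditions: Zn dust, LiCl, THF, 50 °C; then 28 (1.3 equiv), Pd(OAc)2 (4 mol%), SPhos (8 mol%), THF, 0 °C → rt
Reagents that add atoms: none
Why: LiCl-promoted zinc insertion into the primary bromide (Knochel) and Negishi coupling with the α-bromoenoate-type electrophile, which undergoes fast oxidative addition; the neutral alkylzinc tolerates the ester and does not add to the butenolide without catalyst.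

Step 16
Reactants: 30 methyl 20-[(4-methoxybenzyl)oxy]labda-8(17),13-dien-16,15-olid-19-oate
Product: 31 methyl 20-hydroxylabda-8(17),13-dien-16,15-olid-19-oate
Conditions: DDQ, CH2Cl2/pH 7 buffer 10:1, 0 °C → rt; crude product used at once
Reagents that add atoms: none
Why: Oxidative PMB cleavage by DDQ under neutral buffered conditions leaves the butenolide and exocyclic alkene alone; the hydroxy ester is carried forward immediately so that it cannot close to the 19,20-lactone.

Step 17
Reactants: 31 methyl 20-hydroxylabda-8(17),13-dien-16,15-olid-19-oate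
Product: 32 methyl 20-oxolabda-8(17),13-dien-16,15-olid-19-oate (target)
Conditions: Dess–Martin periodinane, CH2Cl2, 0 °C → rt
Reagents that add atoms: none
Why: Dess–Martin oxidation of the neopentyl primary alcohol gives the non-enolisable C20 aldehyde; no stereocentre is affected.

## Compound list

1 | 2-(2-bromoethyl)-1,3-dioxolane | BrCCC1OCCO1 | starting material
2 | prop-2-yn-1-ol | C#CCO | starting material
3 | [2-(1,3-dioxolan-2-yl)ethyl]magnesium bromide | Br[Mg]CCC1OCCO1 | intermediate
4 | (Z)-alkenylmagnesium alkoxide from anti-addition of 3 to the alkoxide of 2 (Mg on C3 cis to CH2O) | Br[Mg]OC/C(CCC1OCCO1)=C\[Mg]Br | intermediate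
5 | (2Z)-2-[2-(1,3-dioxolan-2-yl)ethyl]-3-iodoprop-2-en-1-ol (I cis to CH2OH) | OC/C(CCC1OCCO1)=C\I | intermediate
6 | 2-[(3Z)-4-iodo-3-{[(4-methoxybenzyl)oxy]methyl}but-3-en-1-yl]-1,3-dioxolane | COc1ccc(COC/C(CCC2OCCO2)=C\I)cc1 | intermediate
7 | (4Z)-5-iodo-4-{[(4-methoxybenzyl)oxy]methyl}pent-4-enal | O=CCC/C(COCc1ccc(OC)cc1)=C/I | intermediate
8 | methyl propionate | CCC(=O)OC | starting material
9 | lithium enolate of methyl propionate | CC=C(OC)O[Li] | intermediate
10 | methyl (6Z)-3-hydroxy-7-iodo-6-{[(4-methoxybenzyl)oxy]methyl}-2-methylhept-6-enoate (diastereomer mixture at C2/C3) | COC(=O)C(C)C(O)CC/C(COCc1ccc(OC)cc1)=C/I | intermediate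
11 | methyl (6Z)-7-iodo-6-{[(4-methoxybenzyl)oxy]methyl}-2-methyl-3-oxohept-6-enoate (racemic at C2) | COC(=O)C(C)C(=O)CC/C(COCc1ccc(OC)cc1)=C/I | intermediate
12 | but-3-yn-1-ol | C#CCCO | starting material
13 | tert-butyl(but-3-yn-1-yloxy)dimethylsilane | C#CCCO[Si](C)(C)C(C)(C)C | intermediate
14 | ethylene oxide | C1CO1 | starting material
15 | [(1E)-4-{[tert-butyl(dimethyl)silyl]oxy}-2-methylbut-1-en-1-yl]dimethylalumane | C[Al](C)/C=C(\C)CCO[Si](C)(C)C(C)(C)C | intermediate
16 | lithium butyl[(1E)-4-{[tert-butyl(dimethyl)silyl]oxy}-2-methylbut-1-en-1-yl]dimethylaluminate | [Li+].CCCC[Al-](C)(C)/C=C(\C)CCO[Si](C)(C)C(C)(C)C | intermediate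
17 | (3E)-6-{[tert-butyl(dimethyl)silyl]oxy}-4-methylhex-3-en-1-ol | OCC/C=C(\C)CCO[Si](C)(C)C(C)(C)C | intermediate
18 | {[(3E)-6-bromo-3-methylhex-3-en-1-yl]oxy}(tert-butyl)dimethylsilane | BrCC/C=C(\C)CCO[Si](C)(C)C(C)(C)C | intermediate
19 | (3E)-6-bromo-3-methylhex-3-en-1-ol | OCC/C(C)=C/CCBr | intermediate
20 | (3E)-6-bromo-1-iodo-3-methylhex-3-ene | ICC/C(C)=C/CCBr | intermediate
21 | [(3E)-6-bromo-3-methylhex-3-en-1-yl]zinc iodide | BrCC/C=C(\C)CC[Zn]I | intermediate
22 | methyl (6Z,10E)-13-bromo-6-{[(4-methoxybenzyl)oxy]methyl}-2,10-dimethyl-3-oxotrideca-6,10-dienoate (racemic at C2) | COC(=O)C(C)C(=O)CC/C(COCc1ccc(OC)cc1)=C/CC/C(C)=C/CCBr | intermediate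
23 | methyl 12-bromo-20-[(4-methoxybenzyl)oxy]-3-oxo-13,14,15,16-tetranorlabd-8(17)-en-19-oate (trans-decalin; 4α-CH3, 4β-CO2Me, 5α-H, 9α-H with 9β-CH2CH2Br, 10β-CH2OPMB) | C=C1CC[C@@H]2[C@](COCc3ccc(OC)cc3)(CCC(=O)[C@]2(C)C(=O)OC)[C@H]1CCBr | intermediate
24 | C3 tosylhydrazone of 23 | C=C1CC[C@@H]2[C@](COCc3ccc(OC)cc3)(CCC(=NNS(=O)(=O)c3ccc(C)cc3)[C@]2(C)C(=O)OC)[C@H]1CCBr | intermediate
25 | methyl 12-bromo-20-[(4-methoxybenzyl)oxy]-13,14,15,16-tetranorlabd-8(17)-en-19-oate (configuration as 23) | C=C1CC[C@@H]2[C@](COCc3ccc(OC)cc3)(CCC[C@]2(C)C(=O)OC)[C@H]1CCBr | intermediate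
26 | furan-2(5H)-one | O=C1OCC=C1 | starting material
27 | trans-3,4-dibromodihydrofuran-2(3H)-one (racemic) | O=C1OCC(Br)C1Br | intermediate
28 | 3-bromofuran-2(5H)-one | O=C1OCC=C1Br | intermediate
29 | C12 alkylzinc bromide derived from 25 | C=C1CC[C@@H]2[C@](COCc3ccc(OC)cc3)(CCC[C@]2(C)C(=O)OC)[C@H]1CC[Zn]Br | intermediate
30 | methyl 20-[(4-methoxybenzyl)oxy]labda-8(17),13-dien-16,15-olid-19-oate (configuration as 23) | C=C1CC[C@@H]2[C@](COCc3ccc(OC)cc3)(CCC[C@]2(C)C(=O)OC)[C@H]1CCC1=CCOC1=O | intermediate
31 | methyl 20-hydroxylabda-8(17),13-dien-16,15-olid-19-oate (configuration as 23) | C=C1CC[C@@H]2[C@](CO)(CCC[C@]2(C)C(=O)OC)[C@H]1CCC1=CCOC1=O | intermediate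
32 | methyl (4S,5R,9S,10S)-20-oxolabda-8(17),13-dien-16,15-olid-19-oate = methyl (1S,4aS,5S,8aR)-4a-formyl-1-methyl-6-methylidene-5-[2-(2-oxo-2,5-dihydrofuran-3-yl)ethyl]decahydronaphthalene-1-carboxylate | C=C1CC[C@@H]2[C@](C=O)(CCC[C@]2(C)C(=O)OC)[C@H]1CCC1=CCOC1=O | target

## Step count and risk

Total steps: 17. Longest linear sequence: 11 steps (1–5, 11, 12, 13, 15, 16, 17; the branch 6–10, 11, 12, 13, 15, 16, 17 is equally long). Steps 6–10 and step 14 run in parallel branches.

The three steps most likely to fail are steps 11, 12 and 13.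

Step 11 (Negishi union in the presence of the acidic β-keto ester C–H). If protonolysis of the alkylzinc or Pd-enolate side reactions dominate, the order of operations is changed so that no acidic C–H is present at the coupling. The fallback sets out from 6 (with zinc reagent 21 made from 20 as before) and comes back at 22. Zinc reagent 21 is coupled with the acetal-protected vinyl iodide 6 under the same Pd conditions to give the diene acetal F1. Hydrolysis with 1 M HCl/THF gives the dienal F2. Aldol addition of enolate 9 at −78 °C (the primary bromide is not alkylated at this temperature) gives the β-hydroxy ester F3, and Dess–Martin oxidation returns 22. This costs three post-union steps but uses only standard chemistry.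

Step 12 (the proposed new Cu/BOX-electrocatalytic asymmetric bicyclisation). The uncertainties are whether the Cu-bound enolate is oxidised cleanly, the level of enantioselectivity with a methyl ester, and the exo/endo olefin ratio. The fallback sets out from 22 and comes back at 23. It is the known Snider oxidative free-radical cyclisation: Mn(OAc)3·2H2O (2.2 equiv), Cu(OAc)2·H2O (1 equiv), degassed AcOH, rt. This is established to give trans-fused 4-methyl-4-carbomethoxy-3-oxo decalins with an exocyclic alkene, and here delivers the racemic bicyclic keto ester F4. Resolution by preparative chiral SFC returns enantiopure 23.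

Step 13 (deoxygenation of the hindered C3 ketone next to the quaternary C4). Hydrazone formation may be slow or the reduction incomplete. A tin hydride route is not possible while the C12 bromide is present, so the fallback installs the butenolide first. It sets out from 23 and comes back at 30, bypassing 25 and step 15. Zinc insertion (Zn, LiCl, THF, 50 °C) and Negishi coupling with 28 give the keto butenolide F5. Luche reduction (NaBH4, CeCl3·7H2O, MeOH, −40 °C) gives the 3β-alcohol F6 without reducing the butenolide. Thiocarbonyldiimidazole with DMAP in 1,2-dichloroethane at 70 °C gives the imidazolylthiocarbonate F7, and Barton–McCombie deoxygenation (Bu3SnH, AIBN, toluene, 100 °C) returns 30.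

## Further compounds

F1 | step 11 | diene acetal 2-[(3Z,7E)-10-bromo-3-{[(4-methoxybenzyl)oxy]methyl}-7-methyldeca-3,7-dien-1-yl]-1,3-dioxolane | BrCC/C=C(\C)CC/C=C(\COCc1ccc(OC)cc1)CCC1OCCO1
F2 | step 11 | dienal (4Z,8E)-11-bromo-4-{[(4-methoxybenzyl)oxy]methyl}-8-methylundeca-4,8-dienal | BrCC/C=C(\C)CC/C=C(\COCc1ccc(OC)cc1)CCC=O
F3 | step 11 | β-hydroxy ester methyl (6Z,10E)-13-bromo-3-hydroxy-6-{[(4-methoxybenzyl)oxy]methyl}-2,10-dimethyltrideca-6,10-dienoate | COC(=O)C(C)C(O)CC/C(COCc1ccc(OC)cc1)=C/CC/C(C)=C/CCBr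
F4 | step 12 | racemic bicyclic keto ester (23 and its mirror image, 1:1) | C=C1CC[C@@H]2[C@](COCc3ccc(OC)cc3)(CCC(=O)[C@]2(C)C(=O)OC)[C@H]1CCBr.C=C1CC[C@H]2[C@@](COCc3ccc(OC)cc3)(CCC(=O)[C@@]2(C)C(=O)OC)[C@@H]1CCBr
F5 | step 13 | keto butenolide methyl 20-[(4-methoxybenzyl)oxy]-3-oxolabda-8(17),13-dien-16,15-olid-19-oate | C=C1CC[C@@H]2[C@](COCc3ccc(OC)cc3)(CCC(=O)[C@]2(C)C(=O)OC)[C@H]1CCC1=CCOC1=O
F6 | step 13 | 3β-alcohol methyl 3β-hydroxy-20-[(4-methoxybenzyl)oxy]labda-8(17),13-dien-16,15-olid-19-oate | C=C1CC[C@@H]2[C@](COCc3ccc(OC)cc3)(CC[C@H](O)[C@]2(C)C(=O)OC)[C@H]1CCC1=CCOC1=O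
F7 | step 13 | imidazolylthiocarbonate methyl 3β-[(1H-imidazol-1-ylcarbonothioyl)oxy]-20-[(4-methoxybenzyl)oxy]labda-8(17),13-dien-16,15-olid-19-oate | C=C1CC[C@@H]2[C@](COCc3ccc(OC)cc3)(CC[C@H](OC(=S)n3ccnc3)[C@]2(C)C(=O)OC)[C@H]1CCC1=CCOC1=O
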